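**Strategy.** The route rests on cutting the cyclohexene-1,3-dione ring of the bicyclo[3.2.1]oct-3-ene-2,8-dione (C1, C2, C3, C4, C5, C8) by a retro 1,2-acyl shift: its bridgehead C1–H, flanked by the C2 and C8 carbonyls, marks an α,β-epoxy ketone rearrangement. In one operation the C2 acyl group moves from C8 to C1, so the cyclopentenone ring (C8, C2, C3, C4, C5) of an angular triquinane expands by one carbon into the enedione ring, C8 becomes the bridging ketone and C1 is set. The precursor is the C8–C1 epoxide of a cross-conjugated triquinane dienone, built by Claisen rearrangement and double aldol condensation onto an indane-fused cyclopentanone.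

Key step: step 13

Remark (numbering): C1–C8 are the atoms of the bicyclo[3.2.1]oct-3-ene-2,8-dione: C1 bridgehead CH, C2 and C8 ketones, C3=C4, C5 quaternary bridgehead, C6 bearing 4-hydroxyphenyl, C7 bearing 3,5-dihydroxyphenyl. C9 (on C4) and C10 are the ring-fusion CH carbons of the cyclopentane fused at C4–C5, C11 (on C5) is its aryl-bearing CH, and C12 is the aryl-bearing CH of the indane. The same atom numbers are used in all intermediates.

Remark (protection): all seven phenols are carried as methyl ethers and released in the last step.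

Remark (absolute configuration): it is fixed in step 2; the enantiomer of the pyridine-oxazoline ligand that delivers (1S,4R)-7 is assumed.

**Step 1**
Reactants: 1 3-(4-methoxyphenyl)prop-2-yn-1-ol; 2 (3,5-dimethoxyphenyl)magnesium chloride
Product: 4 (E)-2-(3,5-dimethoxyphenyl)-3-(4-methoxyphenyl)prop-2-en-1-ol, via alkenylmagnesium chelate 3 (not isolated)
Conditions: 2 (3 equiv), CuI (10 mol %), THF, 0 to 65 °C; then aq. NH4Cl
Reagents that add atoms: none
Why: Copper-catalysed anti-carbomagnesiation of a propargylic alcohol, in which the magnesium alkoxide directs the aryl group to the proximal alkyne carbon and forms the five-membered chelate 3, so that protonolysis should give the (E)-alkene with the two aryl groups cis.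

**Step 2**
Reactants: 5 cyclopent-3-en-1-ol; 6 4-methoxybenzenediazonium tetrafluoroborate
Product: 7 (1S,4R)-4-(4-methoxyphenyl)cyclopent-2-en-1-ol
Conditions: Pd(OCOCF3)2 (5 mol %), chiral 4-tert-butyl-2-(pyridin-2-yl)-4,5-dihydrooxazole ligand (10 mol %), 2,6-di-tert-butyl-4-methylpyridine, MeOH, 40 °C
Reagents that add atoms: none
Why: Enantioselective Heck–Matsuda desymmetrisation, in which the hydroxyl group directs syn aryl-palladation to its own face, the chiral ligand selects between the enantiotopic alkene carbons and β-hydride elimination away from the new centre gives the cis allylic alcohol, setting C11.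

**Step 3**
Reactants: 7 (1S,4R)-4-(4-methoxyphenyl)cyclopent-2-en-1-ol
Product: 8 (R)-4-(4-methoxyphenyl)cyclopent-2-en-1-one
Conditions: Dess–Martin periodinane, CH2Cl2, 0 °C to rt
Reagents that add atoms: none
Why: Dess–Martin oxidation of the secondary allylic alcohol under non-basic conditions should give the enone without epimerising the γ-stereocentre C11.

**Step 4**
Reactants: 8 (R)-4-(4-methoxyphenyl)cyclopent-2-en-1-one; 2 (3,5-dimethoxyphenyl)magnesium chloride; 9 4-methoxybenzaldehyde
Product: 11 2,3-trans-3,4-trans-3-(3,5-dimethoxyphenyl)-2-[hydroxy(4-methoxyphenyl)methyl]-4-(4-methoxyphenyl)cyclopentan-1-one (carbinol epimers), via magnesium enolate 10 (not isolated)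
Conditions: CuBr·SMe2 (10 mol %), THF, −78 °C; then 9, −78 to −40 °C; aq. NH4Cl
Reagents that add atoms: none
Why: Tandem copper-catalysed conjugate addition and aldol reaction, in which the aryl group adds anti to the C11 aryl group (C10 trans) and the regiodefined enolate 10 is trapped at C9 by the aldehyde; the carbinol configuration is lost in step 5.

**Step 5**
Reactants: 11 aldol adduct (carbinol epimers)
Product: 13 cis-fused 5,7-dimethoxy-3,8-bis(4-methoxyphenyl)-3,3a,8,8a-tetrahydrocyclopenta[a]inden-1(2H)-one (ketone carbon = C4, CH2 = C5), via benzylidene ketone 12 (not isolated)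
Conditions: CF3SO3H (20 mol %), CH2Cl2, 0 °C to rt
Reagents that add atoms: none
Why: Acid-catalysed dehydration gives the (E)-benzylidene ketone 12, whose O-protonated form is a 4-methoxybenzylic cation at C12 that is captured by the ortho carbon of the neighbouring 3,5-dimethoxyphenyl ring (intramolecular Friedel–Crafts alkylation closing the indane); the tether enforces the cis fusion at C9, and attack on the (E)-alkene from the arene-bearing face places the C12 aryl group on the convex face.

**Step 6**
Reactants: 13 tricyclic ketone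
Product: 14 2-(hydroxymethylene) derivative of 13 (chelated enol of the C5-formyl ketone)
Conditions: NaH, HCO2Et, THF, 0 °C to rt; then dilute HCl
Reagents that add atoms: ethyl formate, CCOC=O
Why: Crossed Claisen condensation (formylation) at C5, the only methylene α to the ketone, gives the stable enolised β-keto aldehyde and introduces the future C8 without creating a stereocentre.

**Step 7**
Reactants: 14 hydroxymethylene ketone; 4 (E)-2-(3,5-dimethoxyphenyl)-3-(4-methoxyphenyl)prop-2-en-1-ol
Product: 16 keto aldehyde with quaternary C5: 13 carrying at C5 a formyl group (cis to the C11 aryl) and a 2-(3,5-dimethoxyphenyl)-1-(4-methoxyphenyl)prop-2-en-1-yl group, via allyl enol ether 15 (not isolated)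
Conditions: PPh3, DIAD, toluene, 0 °C to rt; then 140 °C (sealed tube)
Reagents that add atoms: none
Why: Mitsunobu O-alkylation of the acidic enol gives allyl vinyl ether 15, and its Claisen rearrangement through a chair transition state should form the C5–C6 bond on the face of C5 anti to the C11 aryl group and transfer the (E)-alkene geometry (4-methoxyphenyl equatorial) into the C6 configuration.

**Step 8**
Reactants: 16 keto aldehyde
Product: 18 acetonyl ketone: 16 with the formyl group replaced by CH2C(=O)CH3 (C8H2–C2(=O)–C3H3), via methyl enol ether 17 (not isolated)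
Conditions: Ph3P(+)CH(OMe)CH3 Cl(−), KN(SiMe3)2, THF, −78 to 0 °C; then 1 M HCl, THF, rt
Reagents that add atoms: (1-methoxyethyl)triphenylphosphonium chloride, COC(C)[P+](c1ccccc1)(c1ccccc1)c1ccccc1.[Cl-]; water, O
Why: Wittig reaction of the aldehyde (more reactive than the hindered ring ketone) with the α-methoxyethylidene ylide gives enol ether 17, and mild acid hydrolysis should give the methyl ketone, so that the formyl carbon becomes the C8 methylene.

**Step 9**
Reactants: 18 acetonyl ketone
Product: 19 epoxide of 18 at the C7=C1 alkene (both epimers at C7)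
Conditions: mCPBA, NaHCO3, CH2Cl2, 0 °C
Reagents that add atoms: mCPBA, OOC(=O)c1cccc(Cl)c1
Why: Prilezhaev epoxidation of the only nucleophilic alkene (the 1,1-disubstituted styrene) should leave the ketones and the anisole rings untouched; the epoxide configuration is inconsequential.

**Step 10**
Reactants: 19 epoxide
Product: 20 keto aldehyde: 18 with the side chain ending as CH(3,5-dimethoxyphenyl)–CHO (C7 epimers)
Conditions: BF3·OEt2 (10 mol %), CH2Cl2, −78 °C
Reagents that add atoms: none
Why: Meinwald rearrangement, in which Lewis-acid opening at the tertiary benzylic carbon C7 and a 1,2-hydride shift from the CH2 group give the α-aryl aldehyde (C1); the epimerisable C7 centre is corrected in step 11.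

**Step 11**
Reactants: 20 keto aldehyde
Product: 22 angular triquinane dienone (C1=C8–C2(=O)–C3=C4), via cyclopentene methyl ketone 21 (not isolated)
Conditions: KOH, MeOH/THF, 0 °C to rt
Reagents that add atoms: none
Why: Double intramolecular aldol condensation in which only five-membered rings can form (C8 onto the C1 aldehyde, then the methyl carbon C3 onto the C4 ketone as in cyclopentenone synthesis from 1,4-diketones), while C7 should equilibrate through the aldehyde enolate to the trans arrangement of the C6 and C7 aryl groups.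

**Step 12**
Reactants: 22 triquinane dienone
Product: 23 C8–C1 epoxy ketone (oxygen syn to the C5–C11 bond)
Conditions: t-BuOOH, DBU, CH2Cl2, 0 °C to rt
Reagents that add atoms: tert-butyl hydroperoxide, CC(C)(C)OO
Why: Weitz–Scheffer nucleophilic epoxidation should occur at the less substituted β-carbon C1 of the cross-conjugated dienone, and only the face that keeps the two five-membered rings cis-fused at C5–C8 can close the epoxide.

**Step 13**
Reactants: 23 epoxy ketone
Product: 24 heptamethyl ether of the target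
Conditions: BF3·OEt2 (0.3 equiv), CH2Cl2, −40 to 0 °C
Reagents that add atoms: none
Why: BF3 coordinates the epoxide oxygen and the C1–O bond ionises while the C2 acyl carbon, anti-periplanar to it on the opposite face of the five-membered ring, migrates from C8 to C1 and C8–O becomes the bridging ketone (semipinacol 1,2-acyl shift, the known Lewis-acid rearrangement of α,β-epoxy ketones to 1,3-diketones). No ring is closed by cyclisation: the cyclopentenone ring (C8, C2, C3, C4, C5) expands to the six-membered enedione ring (C1, C2, C3, C4, C5, C8) by insertion of C1, while the cyclopentane C5–C8–C1–C7–C6 is kept, which converts the angular triquinane into the bicyclo[3.2.1]octene. The new stereocentre C1 forms with inversion (the acyl group enters anti to the departing oxygen) and, as a bridgehead, can only take the configuration dictated by C5. The step needs C1–O rather than C8–O cleavage and acyl rather than alkyl (C5) or aryl (from C7) migration; cation character at the α-keto carbon C8 is disfavoured, carbonyl formation at C8 drives the acyl shift, and the meta-methoxylated aryl group on C7 is a poor participating group.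

**Step 14**
Reactants: 24 heptamethyl ether
Product: 25 CNP0407321.1 (target)
Conditions: BBr3 (excess), CH2Cl2, −78 to 0 °C; then MeOH/H2O
Reagents that add atoms: none
Why: Lewis-acid cleavage of the seven aryl methyl ethers with BBr3 and hydrolysis of the aryl borates should free the phenols without touching a stereocentre, since the bridgehead C1 between the two ketones cannot enolise.

**Compound list**

1 | 3-(4-methoxyphenyl)prop-2-yn-1-ol | OCC#Cc1ccc(OC)cc1 | starting material
2 | (3,5-dimethoxyphenyl)magnesium chloride (THF solution) | COc1cc(OC)cc([Mg]Cl)c1 | starting material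
3 | 4-(3,5-dimethoxyphenyl)-3-(4-methoxyphenyl)-2,5-dihydro-1,2-oxamagnesole (alkenylmagnesium chelate) | COc1ccc(cc1)C1=C(c2cc(OC)cc(OC)c2)CO[Mg]1 | intermediate (not isolated)
4 | (E)-2-(3,5-dimethoxyphenyl)-3-(4-methoxyphenyl)prop-2-en-1-ol | OC/C(c1cc(OC)cc(OC)c1)=C/c1ccc(OC)cc1 | intermediate
5 | cyclopent-3-en-1-ol | OC1CC=CC1 | starting material
6 | 4-methoxybenzenediazonium tetrafluoroborate | COc1ccc(cc1)[N+]#N.F[B-](F)(F)F | starting material
7 | (1S,4R)-4-(4-methoxyphenyl)cyclopent-2-en-1-ol (cis) | O[C@@H]1C=C[C@H](c2ccc(OC)cc2)C1 | intermediate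
8 | (R)-4-(4-methoxyphenyl)cyclopent-2-en-1-one | O=C1C=C[C@H](c2ccc(OC)cc2)C1 | intermediate
9 | 4-methoxybenzaldehyde | COc1ccc(C=O)cc1 | starting material
10 | chloromagnesium enolate of trans-3-(3,5-dimethoxyphenyl)-4-(4-methoxyphenyl)cyclopentanone (enolate C4=C9) | Cl[Mg]OC1=C[C@@H](c2cc(OC)cc(OC)c2)[C@H](c2ccc(OC)cc2)C1 | intermediate (not isolated)
11 | 2,3-trans-3,4-trans-3-(3,5-dimethoxyphenyl)-2-[hydroxy(4-methoxyphenyl)methyl]-4-(4-methoxyphenyl)cyclopentan-1-one (carbinol epimers) | O=C1[C@H](C(O)c2ccc(OC)cc2)[C@@H](c2cc(OC)cc(OC)c2)[C@H](c2ccc(OC)cc2)C1 | intermediate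
12 | trans-3-(3,5-dimethoxyphenyl)-2-[(E)-4-methoxybenzylidene]-4-(4-methoxyphenyl)cyclopentan-1-one | O=C1/C(=C/c2ccc(OC)cc2)[C@@H](c2cc(OC)cc(OC)c2)[C@H](c2ccc(OC)cc2)C1 | intermediate (not isolated)
13 | cis-fused 5,7-dimethoxy-3,8-bis(4-methoxyphenyl)-3,3a,8,8a-tetrahydrocyclopenta[a]inden-1(2H)-one (H-3/H-3a trans, H-8/H-8a trans) | O=C1[C@H]2[C@H](c3ccc(OC)cc3)c3c(OC)cc(OC)cc3[C@H]2[C@H](c2ccc(OC)cc2)C1 | intermediate
14 | 2-(hydroxymethylene) derivative of 13 (chelated Z enol) | O=C1[C@H]2[C@H](c3ccc(OC)cc3)c3c(OC)cc(OC)cc3[C@H]2[C@H](c2ccc(OC)cc2)/C1=C/O | intermediate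
15 | (E)-enol ether of 14 with the (E)-2-(3,5-dimethoxyphenyl)-3-(4-methoxyphenyl)allyl group on oxygen | O=C1[C@H]2[C@H](c3ccc(OC)cc3)c3c(OC)cc(OC)cc3[C@H]2[C@H](c2ccc(OC)cc2)/C1=C\OC/C(c1cc(OC)cc(OC)c1)=C/c1ccc(OC)cc1 | intermediate (not isolated)
16 | keto aldehyde with quaternary C5: formyl (C8) cis to the C11 aryl, 2-(3,5-dimethoxyphenyl)-1-(4-methoxyphenyl)prop-2-en-1-yl group (C6, C7, C1) trans | O=C1[C@H]2[C@H](c3ccc(OC)cc3)c3c(OC)cc(OC)cc3[C@H]2[C@H](c2ccc(OC)cc2)[C@@]1(C=O)[C@H](c1ccc(OC)cc1)C(=C)c1cc(OC)cc(OC)c1 | intermediate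
17 | 2-methoxyprop-1-enyl analogue of 16 (enol ether, E/Z mixture) | O=C1[C@H]2[C@H](c3ccc(OC)cc3)c3c(OC)cc(OC)cc3[C@H]2[C@H](c2ccc(OC)cc2)[C@@]1(C=C(C)OC)[C@H](c1ccc(OC)cc1)C(=C)c1cc(OC)cc(OC)c1 | intermediate (not isolated)
18 | acetonyl ketone (2-oxopropyl on C5) | O=C1[C@H]2[C@H](c3ccc(OC)cc3)c3c(OC)cc(OC)cc3[C@H]2[C@H](c2ccc(OC)cc2)[C@@]1(CC(C)=O)[C@H](c1ccc(OC)cc1)C(=C)c1cc(OC)cc(OC)c1 | intermediate
19 | epoxide of 18 at C7–C1 (C7 epimers) | O=C1[C@H]2[C@H](c3ccc(OC)cc3)c3c(OC)cc(OC)cc3[C@H]2[C@H](c2ccc(OC)cc2)[C@@]1(CC(C)=O)[C@H](c1ccc(OC)cc1)C1(CO1)c1cc(OC)cc(OC)c1 | intermediate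
20 | keto aldehyde with C1 as CHO on C7 (C7 epimers) | O=C1[C@H]2[C@H](c3ccc(OC)cc3)c3c(OC)cc(OC)cc3[C@H]2[C@H](c2ccc(OC)cc2)[C@@]1(CC(C)=O)[C@H](c1ccc(OC)cc1)C(C=O)c1cc(OC)cc(OC)c1 | intermediate
21 | spiro cyclopentene methyl ketone (C8=C1 formed, C4 ketone intact, C6/C7 aryl groups trans) | O=C1[C@H]2[C@H](c3ccc(OC)cc3)c3c(OC)cc(OC)cc3[C@H]2[C@H](c2ccc(OC)cc2)[C@]13C(C(C)=O)=C[C@H](c1cc(OC)cc(OC)c1)[C@H]3c1ccc(OC)cc1 | intermediate (not isolated)
22 | angular triquinane dienone | O=C1C=C2[C@H]3[C@H](c4ccc(OC)cc4)c4c(OC)cc(OC)cc4[C@H]3[C@H](c3ccc(OC)cc3)[C@]24C1=C[C@H](c1cc(OC)cc(OC)c1)[C@H]4c1ccc(OC)cc1 | intermediate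
23 | C8–C1 epoxy ketone | O=C1C=C2[C@H]3[C@H](c4ccc(OC)cc4)c4c(OC)cc(OC)cc4[C@H]3[C@H](c3ccc(OC)cc3)[C@]24[C@]15O[C@H]5[C@H](c1cc(OC)cc(OC)c1)[C@H]4c1ccc(OC)cc1 | intermediate
24 | heptamethyl ether of the target | O=C1C=C2[C@H]3[C@H](c4ccc(OC)cc4)c4c(OC)cc(OC)cc4[C@H]3[C@H](c3ccc(OC)cc3)[C@]23C(=O)[C@H]1[C@H](c1cc(OC)cc(OC)c1)[C@H]3c1ccc(OC)cc1 | intermediate
25 | CNP0407321.1 | O=C1C=C2[C@H]3[C@H](c4ccc(O)cc4)c4c(O)cc(O)cc4[C@H]3[C@H](c3ccc(O)cc3)[C@]23C(=O)[C@H]1[C@H](c1cc(O)cc(O)c1)[C@H]3c1ccc(O)cc1 | target

**Step count and risk**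

Total step count: 14. Longest linear sequence: 13 steps (steps 2 to 14; step 1 supplies the allyl fragment).

Steps most likely to fail:

1. Step 7 (O-allylation and Claisen rearrangement). The rearrangement may run through a boat-like transition state, or through the (Z)-enol ether formed in the Mitsunobu stage, and then deliver the C6 epimer; C-alkylation in place of O-alkylation would add to the loss. Fallback, setting out from 1 and 14 and returning at 16: the geometry of the allyl partner is inverted. Rhodium-catalysed syn-hydroarylation of 1 with 3,5-dimethoxyphenylboronic acid ([Rh(OH)(cod)]2, dioxane/H2O, 80 °C, aryl to the alkyne carbon remote from the existing aryl group) should give (Z)-2-(3,5-dimethoxyphenyl)-3-(4-methoxyphenyl)prop-2-en-1-ol F1. Mitsunobu O-alkylation of 14 with F1 gives the enol ether F2, and its rearrangement through the same transition-state topology that caused the failure places the 4-methoxyphenyl group correctly and leads to 16.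

2. Step 8 (homologation of the formyl group). The basic ylide may trigger retro-Claisen deformylation of the non-enolisable β-keto aldehyde, and olefination of the neopentyl aldehyde may be slow. Fallback, from 16 to 18: a Henry reaction with nitroethane under a weakly basic amine catalyst (tetramethylguanidine, THF, 0 °C) gives the nitro alcohol F3. Dehydration (MsCl, Et3N, CH2Cl2) gives the nitroalkene F4, and iron powder in acetic acid (reductive Nef-type hydrolysis) gives 18.

3. Step 13 (epoxy ketone rearrangement). The epoxide may open with hydride or aryl shift or with elimination to an allylic alcohol instead of acyl migration. Fallback, from 22 to 24: dihydroxylation of the C8=C1 alkene (OsO4 cat., N-methylmorpholine N-oxide, acetone/H2O) on the face that keeps the rings cis-fused gives the cis-diol F5. Selective mesylation of the secondary C1 hydroxyl (MsCl, Et3N, CH2Cl2, −20 °C) gives the hydroxy mesylate F6, and warming with Et3N in toluene should trigger the same anti 1,2-acyl shift with loss of mesylate (semipinacol rearrangement) to give 24.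

**Further compounds**

F1 | step 7 | (Z)-2-(3,5-dimethoxyphenyl)-3-(4-methoxyphenyl)prop-2-en-1-ol | OC/C(c1cc(OC)cc(OC)c1)=C\c1ccc(OC)cc1
F2 | step 7 | (E)-enol ether of 14 with the (Z)-2-(3,5-dimethoxyphenyl)-3-(4-methoxyphenyl)allyl group on oxygen | O=C1[C@H]2[C@H](c3ccc(OC)cc3)c3c(OC)cc(OC)cc3[C@H]2[C@H](c2ccc(OC)cc2)/C1=C\OC/C(c1cc(OC)cc(OC)c1)=C\c1ccc(OC)cc1
F3 | step 8 | nitro alcohol from 16 and nitroethane (1-hydroxy-2-nitropropyl on C5, diastereomer mixture) | O=C1[C@H]2[C@H](c3ccc(OC)cc3)c3c(OC)cc(OC)cc3[C@H]2[C@H](c2ccc(OC)cc2)[C@@]1(C(O)C(C)[N+](=O)[O-])[C@H](c1ccc(OC)cc1)C(=C)c1cc(OC)cc(OC)c1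
F4 | step 8 | (E)-nitroalkene (2-nitroprop-1-enyl on C5) | O=C1[C@H]2[C@H](c3ccc(OC)cc3)c3c(OC)cc(OC)cc3[C@H]2[C@H](c2ccc(OC)cc2)[C@@]1(/C=C(\C)[N+](=O)[O-])[C@H](c1ccc(OC)cc1)C(=C)c1cc(OC)cc(OC)c1
F5 | step 13 | C8,C1 cis-diol of 22 (both hydroxyls syn to the C5–C11 bond) | O=C1C=C2[C@H]3[C@H](c4ccc(OC)cc4)c4c(OC)cc(OC)cc4[C@H]3[C@H](c3ccc(OC)cc3)[C@]24[C@@]1(O)[C@@H](O)[C@H](c1cc(OC)cc(OC)c1)[C@H]4c1ccc(OC)cc1
F6 | step 13 | C1 mesylate of F5 | O=C1C=C2[C@H]3[C@H](c4ccc(OC)cc4)c4c(OC)cc(OC)cc4[C@H]3[C@H](c3ccc(OC)cc3)[C@]24[C@@]1(O)[C@@H](OS(C)(=O)=O)[C@H](c1cc(OC)cc(OC)c1)[C@H]4c1ccc(OC)cc1
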